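**Retrosynthetic overview**

1. The target is reached from an acetophenone by three operations: O‑11 desilylation, two allyl groups made from two ArCH2Br groups by copper‑catalysed vinylation, and the C2'–OH made from a C2' acetyl group by Baeyer–Villiger oxidation.
2. Key disconnection: the central benzene ring. It has three adjacent oxygenated carbons, C1' (O–C4 of the eudesmane), C2' (OH) and C3' (O‑aryl), and a carbon substituent on C5'. C2'–C5' map onto C3–C6 of a 3‑acetyl‑4‑aryloxy‑6‑(bromomethyl)‑2‑pyrone and C1'/C6' onto a terpenyl ethynyl ether; a [4+2] cycloaddition forms C1'–C2' and C5'–C6', and loss of CO2 gives the arene.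
3. The ynol ether comes from the tertiary C4 alkoxide of the cis‑fused (4R,5S,7R,10R)‑eudesmane‑4,11‑diol (O‑11 as triethylsilyl ether) and trichloroethylene. The pyrone comes from dehydroacetic acid and p‑cresol, with both methyl groups brominated before the cycloaddition.
4. The diol comes from double ozonolysis and double methyl addition on the cis‑fused eudesma‑4(15),11‑diene. The diene comes from (S)‑carvone by cuprate addition (C4–C5 bond), intramolecular enolate alkylation (C1–C10 bond) and removal of the C9 carbonyl.
5. Ring order: ring B (bought as carvone), then ring A (annulation), then the central arene (cycloaddition); the phenoxy ring is bought as p‑cresol.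

Key step: step 12

Remark on the target: the SMILES defines 4R,5S,7R,10R, a cis‑fused decalin with H‑5, the C10 methyl and the C7 side chain on one face and O‑4 on the other (the C5 epimer of the cryptomeridiol skeleton); the terpene is built for this isomer.
Remark on numbering: eudesmane numbers are used for the terpene and primed numbers for the central arene; species that differ from a numbered compound only by deprotonation (alkoxides, enolates, phenoxides) carry no number of their own.

**Route**

Step 1
Reactants: 1 5-chloropent-1-yne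
Product: 3 2-bromo-5-chloropent-1-ene, via alkenylborane 2 (not isolated)
Conditions: B-bromo-9-BBN, CH2Cl2, 0 °C; then AcOH, 0 → 25 °C
Reagents that add atoms: B-bromo-9-borabicyclo[3.3.1]nonane, BrB1C2CCCC1CCC2
Why: Bromoboration–protodeboronation: the B–Br bond adds syn across the terminal alkyne with bromine on the internal carbon, and acetic acid then replaces boron by hydrogen to leave the 2-bromo-1-alkene, the primary chloride being inert throughout.

Step 2
Reactants: 3 2-bromo-5-chloropent-1-ene; 4 (S)-(+)-carvone
Product: 7 (3S,5S)-3-(5-chloropent-1-en-2-yl)-2-methyl-5-(prop-1-en-2-yl)cyclohexan-1-one (both C2 epimers), via alkenyllithium 5 (not isolated), via lithium dialkenylcuprate 6 (not isolated)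
Conditions: 3 (2.2 equiv), t-BuLi (4.4 equiv), Et2O, −78 °C; CuBr·SMe2 (1.1 equiv), −78 → −40 °C; 4, −78 → −30 °C; aq. NH4Cl
Reagents that add atoms: none
Why: Conjugate addition of a Gilman cuprate: Br–Li exchange at −78 °C spares the alkyl chloride, and the cuprate should add to the enone on the face opposite the isopropenyl group, which sets the new centre (future C5) trans to C7, while the methyl-bearing carbon is left as a mixture because it is enolised in the next step.

Step 3
Reactants: 7 chloro ketone
Product: 8 (5R,7S,10S)-eudesma-4(15),11-dien-9-one with cis ring fusion (5β-H; 10β-CH3; 7β-isopropenyl)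
Conditions: KH, THF, 0 → 25 °C
Reagents that add atoms: none
Why: Methylenecyclohexane annulation by intramolecular enolate alkylation: the more substituted potassium enolate displaces the tethered primary chloride (6-exo-tet), and because the tether can reach the enolate π-face only from a pseudo-axial bond on the neighbouring carbon the cis-fused decalone should form, which sets C10 with its methyl cis to H-5 and to the isopropenyl group.

Step 4
Reactants: 8 dienone
Product: 10 (5R,7R,10R)-eudesma-4(15),11-diene with cis ring fusion (5-epi-β-selinene), via hydrazone 9 (not isolated)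
Conditions: N2H4·H2O, diethylene glycol, 130 °C; KOH, 200 °C, under N2
Reagents that add atoms: none
Why: Wolff–Kishner reduction (Huang-Minlon modification) removes the carbonyl that served only to build ring A, the ketone having just one quaternary neighbour, the 1,1-disubstituted alkenes being too weakly acidic to migrate in KOH/glycol, and exclusion of air preventing their reduction by diimide.

Step 5
Reactants: 10 diene
Product: 12 (4aR,7R,8aS)-7-acetyl-4a-methyloctahydronaphthalen-1(2H)-one (cis-fused), via bis-ozonide 11 (not isolated)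
Conditions: O3, CH2Cl2, −78 °C; Me2S, −78 → 25 °C
Reagents that add atoms: ozone, [O-][O+]=O
Why: Ozonolysis cleaves both 1,1-disubstituted alkenes to the ring ketone and the methyl ketone, and the neutral sulfide work-up avoids enolisation at C5, so the cis ring fusion (the less stable one for this decalone) should be kept.

Step 6
Reactants: 12 diketone
Product: 13 (1R,4aR,7R,8aS)-7-(2-hydroxypropan-2-yl)-1,4a-dimethyldecahydronaphthalen-1-ol [(4R,5S,7R,10R)-eudesmane-4,11-diol]
Conditions: MeMgBr, CeCl3, THF, −78 → −20 °C; aq. NH4Cl
Reagents that add atoms: methylmagnesium bromide, C[Mg]Br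
Why: Organocerium 1,2-addition is fast and barely basic, so C5 should not epimerise; the acetyl group should react first and its bulky carbinolate then holds ring B with the C7 group equatorial, a conformer in which the α-face of C4 lies under ring B (1,3-diaxial to C9), so methyl is delivered from the open β-face and C4 is set as 4R (axial 4α-O, equatorial 4β-CH3).

Step 7
Reactants: 13 diol
Product: 14 (1R,4aR,7R,8aS)-1,4a-dimethyl-7-[2-(triethylsilyloxy)propan-2-yl]decahydronaphthalen-1-ol
Conditions: TESOTf (1.1 equiv), 2,6-lutidine, CH2Cl2, −78 °C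
Reagents that add atoms: triethylsilyl trifluoromethanesulfonate, CC[Si](CC)(CC)OS(=O)(=O)C(F)(F)F
Why: Kinetic silylation with a silyl triflate should distinguish the two tertiary alcohols, since the side-chain carbinol is open whereas the C4 hydroxyl is axial on the concave face of the cis-decalin next to the ring fusion.

Step 8
Reactants: 14 mono-silyl ether; 15 trichloroethylene
Product: 18 (1R,4aR,7R,8aS)-1-(ethynyloxy)-1,4a-dimethyl-7-[2-(triethylsilyloxy)propan-2-yl]decahydronaphthalene, via dichlorovinyl ether 16 (not isolated), via lithium alkynyl ether 17 (not isolated)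
Conditions: KH, THF, 0 → 25 °C; 15, −40 → 25 °C; n-BuLi (2.5 equiv), −78 → −40 °C; MeOH, −78 °C; work-up and storage below 0 °C
Reagents that add atoms: none
Why: Ynol ether synthesis from an alkoxide and trichloroethylene: the potassium alkoxide adds to dichloroacetylene formed in the flask, so the crowded C4–O–C bond is made at an sp carbon, and n-BuLi then turns the (E)-1,2-dichlorovinyl ether into the lithium alkynyl ether by elimination and Cl–Li exchange, which is protonated cold because tert-alkyl ethynyl ethers lose ketene by a retro-ene reaction on warming.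

Step 9
Reactants: 19 dehydroacetic acid
Product: 20 3-acetyl-4-chloro-6-methyl-2H-pyran-2-one
Conditions: POCl3, Et3N, toluene, 80 °C
Reagents that add atoms: phosphoryl chloride, O=P(Cl)(Cl)Cl
Why: The 4-hydroxyl is a vinylogous carboxylic acid, so POCl3 should convert it through the dichlorophosphate into the vinylogous acid chloride by addition–elimination, as with 4-hydroxycoumarins.

Step 10
Reactants: 20 chloropyrone; 21 p-cresol
Product: 22 3-acetyl-6-methyl-4-(4-methylphenoxy)-2H-pyran-2-one
Conditions: K2CO3, acetone, 0 → 25 °C
Reagents that add atoms: none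
Why: Addition–elimination (vinylogous acyl substitution) of the phenoxide at C4, which is activated by both the lactone and the acetyl carbonyl.

Step 11
Reactants: 22 aryloxypyrone
Product: 23 3-acetyl-6-(bromomethyl)-4-[4-(bromomethyl)phenoxy]-2H-pyran-2-one
Conditions: NBS (2.1 equiv), AIBN (cat.), PhCF3, 80 °C
Reagents that add atoms: N-bromosuccinimide, BrN1C(=O)CCC1=O
Why: Wohl–Ziegler bromination: the pyrone 6-methyl and the tolyl methyl both give stabilised radicals, the electron-poor pyrone and its aryloxy ring resist electrophilic bromination and the acetyl methyl is not attacked under radical conditions, whereas the same bromination after the cycloaddition would meet an orcinol-type ring prone to nuclear bromination and an acid-labile tert-alkyl aryl ether.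

Step 12
Reactants: 18 terpenyl ethynyl ether; 23 bis(bromomethyl)pyrone
Product: 25 1-{4-(bromomethyl)-2-[4-(bromomethyl)phenoxy]-6-[(1R,4aR,7R,8aS)-1,4a-dimethyl-7-[2-(triethylsilyloxy)propan-2-yl]decahydronaphthalen-1-yl]oxyphenyl}ethan-1-one, via bridged lactone 24 (not isolated)
Conditions: CH2Cl2, 2,6-di-tert-butylpyridine (5 mol%), 12 kbar, 25 °C; then 1 bar, 25 → 40 °C
Reagents that add atoms: none
Why: Inverse-electron-demand Diels–Alder reaction: the pyrone C3–C6 diene, made electron-poor by the lactone and the 3-acetyl group, reacts with the electron-rich ynol ether in a concerted but asynchronous [4+2] cycloaddition, the closest known type being the reaction of 3-acyl- and 3-alkoxycarbonyl-2-pyrones with alkoxyalkynes, ynamines and ketene acetals. The nucleophilic CH carbon of the alkyne bonds to C6 (the δ-carbon of both carbonyl groups) and the oxygen-bearing carbon to C3, so the six-membered carbocycle is closed by intermolecular cycloaddition (bonds C1'–C2' and C5'–C6') to give the bridged lactone 24, and retro-[4+2] loss of CO2 then turns it into the central benzene ring. No lasting stereocentre is formed, since the two bridgehead centres of 24 vanish on aromatisation. The step needs regioselectivity (alkoxy carbon to C3, so that the terpenyloxy group ends ortho to acetyl), which the matched polarisation of the two partners secures, and periselectivity for the ring diene over the acetyl/C3=C4 oxadiene, which the aryloxy donor on C4 and the use of a methyl ketone secure. It must also outrun the retro-ene loss of ketene from the tert-alkyl ynol ether, hence 12 kbar at 25 °C, which accelerates the bimolecular cycloaddition but not the unimolecular fragmentation, with CO2 released after decompression. The bromomethyl groups are bystanders that make the pyrone slightly more electron-poor, and the hindered pyridine scavenges traces of HBr that would otherwise destroy the ynol ether.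

Step 13
Reactants: 25 acetophenone
Product: 26 4-(bromomethyl)-2-[4-(bromomethyl)phenoxy]-6-(terpenyloxy)phenyl acetate (terpenyl as in 25)
Conditions: mCPBA, Na2HPO4, CH2Cl2, 0 → 25 °C
Reagents that add atoms: 3-chloroperoxybenzoic acid, OOC(=O)c1cccc(Cl)c1
Why: Baeyer–Villiger oxidation: in the Criegee adduct the electron-rich 2,6-dioxygenated aryl group should migrate in preference to methyl, the buffer protects the tert-alkyl aryl ether and the silyl ether, and benzylic bromides are inert to peracid.

Step 14
Reactants: 26 aryl acetate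
Product: 27 4-allyl-2-(4-allylphenoxy)-6-[(1R,4aR,7R,8aS)-1,4a-dimethyl-7-[2-(triethylsilyloxy)propan-2-yl]decahydronaphthalen-1-yl]oxyphenol
Conditions: CH2=CHMgBr (6 equiv), Li2CuCl4 (5 mol%), THF, −40 → 0 °C; aq. NH4Cl
Reagents that add atoms: vinylmagnesium bromide, C=C[Mg]Br
Why: Copper-catalysed Grignard cross-coupling at both benzylic bromides gives the two allyl groups while excess reagent cleaves the aryl acetate by acyl addition, and a quinone methide formed from the C2' phenoxide and the para bromomethyl group would be trapped by the same vinyl nucleophile in a 1,6-addition to the same product.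

Step 15
Reactants: 27 silyl ether
Product: 28 4-allyl-2-(4-allylphenoxy)-6-{[(1R,4aR,7R,8aS)-7-(2-hydroxypropan-2-yl)-1,4a-dimethyldecahydronaphthalen-1-yl]oxy}phenol (CNP0254037.2)
Conditions: TBAF, THF, 0 → 25 °C
Reagents that add atoms: none
Why: Fluoride-mediated desilylation of the tertiary triethylsilyl ether, under which the allyl groups, the diaryl ether and the tert-alkyl aryl ether are inert.

**Compound list**

1 | 5-chloropent-1-yne | C#CCCCCl | starting material
2 | (Z)-9-(2-bromo-5-chloropent-1-en-1-yl)-9-borabicyclo[3.3.1]nonane | Br/C(CCCCl)=C\B1C2CCCC1CCC2 | intermediate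
3 | 2-bromo-5-chloropent-1-ene | C=C(Br)CCCCl | intermediate
4 | (S)-(+)-carvone | CC1=CC[C@@H](CC1=O)C(C)=C | starting material
5 | (5-chloropent-1-en-2-yl)lithium | [Li]C(=C)CCCCl | intermediate
6 | lithium bis(5-chloropent-1-en-2-yl)cuprate | [Li+].C=C(CCCCl)[Cu-]C(=C)CCCCl | intermediate
7 | (3S,5S)-3-(5-chloropent-1-en-2-yl)-2-methyl-5-(prop-1-en-2-yl)cyclohexan-1-one (C2 epimers) | ClCCCC(=C)[C@H]1C[C@H](C(C)=C)CC(=O)C1C | intermediate
8 | (5R,7S,10S)-eudesma-4(15),11-dien-9-one, cis-fused | C=C1CCC[C@]2(C)C(=O)C[C@@H](C(C)=C)C[C@@H]21 | intermediate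
9 | hydrazone of 8 | C=C1CCC[C@]2(C)C(=NN)C[C@@H](C(C)=C)C[C@@H]21 | intermediate
10 | (5R,7R,10R)-eudesma-4(15),11-diene, cis-fused (5-epi-β-selinene) | C=C1CCC[C@]2(C)CC[C@@H](C(C)=C)C[C@@H]21 | intermediate
11 | bis(1,2,4-trioxolane) of 10 (both alkenes; spiro centres unassigned) | C13(OCOO3)CCC[C@]2(C)CC[C@@H](C4(C)OCOO4)C[C@@H]21 | intermediate
12 | (4aR,7R,8aS)-7-acetyl-4a-methyloctahydronaphthalen-1(2H)-one | O=C1CCC[C@]2(C)CC[C@@H](C(C)=O)C[C@@H]21 | intermediate
13 | (1R,4aR,7R,8aS)-7-(2-hydroxypropan-2-yl)-1,4a-dimethyldecahydronaphthalen-1-ol | O[C@]1(C)CCC[C@]2(C)CC[C@@H](C(C)(C)O)C[C@@H]21 | intermediate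
14 | (1R,4aR,7R,8aS)-1,4a-dimethyl-7-[2-(triethylsilyloxy)propan-2-yl]decahydronaphthalen-1-ol | O[C@]1(C)CCC[C@]2(C)CC[C@@H](C(C)(C)O[Si](CC)(CC)CC)C[C@@H]21 | intermediate
15 | trichloroethylene | ClC=C(Cl)Cl | starting material
16 | (E)-1,2-dichlorovinyl ether of 14 | Cl/C=C(/Cl)O[C@]1(C)CCC[C@]2(C)CC[C@@H](C(C)(C)O[Si](CC)(CC)CC)C[C@@H]21 | intermediate
17 | lithium alkynyl ether (lithium acetylide of 18) | [Li]C#CO[C@]1(C)CCC[C@]2(C)CC[C@@H](C(C)(C)O[Si](CC)(CC)CC)C[C@@H]21 | intermediate
18 | (1R,4aR,7R,8aS)-1-(ethynyloxy)-1,4a-dimethyl-7-[2-(triethylsilyloxy)propan-2-yl]decahydronaphthalene | C#CO[C@]1(C)CCC[C@]2(C)CC[C@@H](C(C)(C)O[Si](CC)(CC)CC)C[C@@H]21 | intermediate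
19 | dehydroacetic acid | CC(=O)C1=C(O)C=C(C)OC1=O | starting material
20 | 3-acetyl-4-chloro-6-methyl-2H-pyran-2-one | CC(=O)C1=C(Cl)C=C(C)OC1=O | intermediate
21 | p-cresol | Cc1ccc(O)cc1 | starting material
22 | 3-acetyl-6-methyl-4-(4-methylphenoxy)-2H-pyran-2-one | CC(=O)C1=C(Oc2ccc(C)cc2)C=C(C)OC1=O | intermediate
23 | 3-acetyl-6-(bromomethyl)-4-[4-(bromomethyl)phenoxy]-2H-pyran-2-one | CC(=O)C1=C(Oc2ccc(CBr)cc2)C=C(CBr)OC1=O | intermediate
24 | 2-oxabicyclo[2.2.2]octa-5,7-dien-3-one cycloadduct of 18 and 23 (bridgeheads unassigned) | CC(=O)C12C(=O)OC(CBr)(C=C1Oc1ccc(CBr)cc1)C=C2O[C@]3(C)CCC[C@]4(C)CC[C@@H](C(C)(C)O[Si](CC)(CC)CC)C[C@@H]43 | intermediate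
25 | 2-terpenyloxy-4-(bromomethyl)-6-[4-(bromomethyl)phenoxy]acetophenone (O-11 triethylsilyl ether) | CC(=O)c1c(Oc2ccc(CBr)cc2)cc(CBr)cc1O[C@]3(C)CCC[C@]4(C)CC[C@@H](C(C)(C)O[Si](CC)(CC)CC)C[C@@H]43 | intermediate
26 | corresponding aryl acetate | CC(=O)Oc1c(Oc2ccc(CBr)cc2)cc(CBr)cc1O[C@]3(C)CCC[C@]4(C)CC[C@@H](C(C)(C)O[Si](CC)(CC)CC)C[C@@H]43 | intermediate
27 | O-11 triethylsilyl ether of the target | C=CCc1ccc(Oc2cc(CC=C)cc(O[C@]3(C)CCC[C@]4(C)CC[C@@H](C(C)(C)O[Si](CC)(CC)CC)C[C@@H]43)c2O)cc1 | intermediate
28 | CNP0254037.2 | C=CCc1ccc(Oc2cc(CC=C)cc(O[C@]3(C)CCC[C@]4(C)CC[C@@H](C(C)(C)O)C[C@@H]43)c2O)cc1 | target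

**Step count**

Total step count: 15. Longest linear sequence: 12 steps (steps 1–8, then 12–15) from 5-chloropent-1-yne, or 11 from (S)-carvone.

**Three steps most likely to fail**

1. Step 12 (cycloaddition). The tert-alkyl ynol ether may fragment by retro-ene loss of ketene, add to the acetyl/C3=C4 oxadiene, or fail to add to the donor-substituted pyrone before the wanted cycloaddition occurs. Fallback, setting out from 14 and coming back at 27: the C1'–O bond is made by nucleophilic aromatic substitution on a ring that is already complete. Commercial 4-bromo-2,6-difluorobenzaldehyde and 4-bromophenol (K2CO3, DMF, 0 °C) give 4-bromo-2-(4-bromophenoxy)-6-fluorobenzaldehyde F1. The potassium alkoxide of 14 (KH, THF) displaces the fluoride ortho to the formyl group and gives the terpenyl aryl ether aldehyde F2. Dakin-type oxidation of the aldehyde (mCPBA, Na2HPO4) gives the aryl formate F3, and methanolysis (K2CO3, MeOH) gives the dibromophenol F4. A double Stille coupling with allyltributylstannane (Pd(PPh3)4, toluene, 90 °C) then gives 27, so no alkene is exposed to peracid or strong base.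

2. Step 8 (ynol ether). The axial, concave-face alkoxide may add too slowly to dichloroacetylene, or the product may be lost by ketene extrusion during work-up. Fallback, setting out from 14 and coming back at 18 through 17: the C–O bond is made by acylation and the second alkyne carbon is added by olefination. The alkoxide of 14 is formylated (KH, then 2,2,2-trifluoroethyl formate) to the terpenyl formate F5. Corey–Fuchs-type dibromo-olefination of the formate carbonyl (CBr4, PPh3, CH2Cl2) gives the 2,2-dibromovinyl ether F6. n-BuLi (2.2 equiv, −78 °C) converts it by Br–Li exchange and elimination into 17, which is protonated to 18 as in step 8.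

3. Step 14 (double vinylation). Once the acetate is cleaved, the C2' phenoxide can expel the para benzylic bromide and the resulting quinone methide can oligomerise; the benzylic bromides can also homocouple under Grignard conditions. Fallback, setting out from 26 and coming back at 27: a neutral Stille coupling of 26 with tributyl(vinyl)stannane (Pd(PPh3)4, toluene, 80 °C) keeps the acetate in place and gives the diallyl aryl acetate F7. K2CO3 in MeOH then frees the phenol and gives 27.

Further compounds
F1 | step 12 | 4-bromo-2-(4-bromophenoxy)-6-fluorobenzaldehyde | O=Cc1c(F)cc(Br)cc1Oc1ccc(Br)cc1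
F2 | step 12 | 4-bromo-2-(4-bromophenoxy)-6-(terpenyloxy)benzaldehyde (terpenyl as in 14) | O=Cc1c(Oc2ccc(Br)cc2)cc(Br)cc1O[C@]3(C)CCC[C@]4(C)CC[C@@H](C(C)(C)O[Si](CC)(CC)CC)C[C@@H]43
F3 | step 12 | 4-bromo-2-(4-bromophenoxy)-6-(terpenyloxy)phenyl formate | O=COc1c(Oc2ccc(Br)cc2)cc(Br)cc1O[C@]3(C)CCC[C@]4(C)CC[C@@H](C(C)(C)O[Si](CC)(CC)CC)C[C@@H]43
F4 | step 12 | 4-bromo-2-(4-bromophenoxy)-6-(terpenyloxy)phenol | Oc1c(Oc2ccc(Br)cc2)cc(Br)cc1O[C@]3(C)CCC[C@]4(C)CC[C@@H](C(C)(C)O[Si](CC)(CC)CC)C[C@@H]43
F5 | step 8 | formate ester of 14 | O=CO[C@]1(C)CCC[C@]2(C)CC[C@@H](C(C)(C)O[Si](CC)(CC)CC)C[C@@H]21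
F6 | step 8 | 2,2-dibromovinyl ether of 14 | BrC(Br)=CO[C@]1(C)CCC[C@]2(C)CC[C@@H](C(C)(C)O[Si](CC)(CC)CC)C[C@@H]21
F7 | step 14 | 4-allyl-2-(4-allylphenoxy)-6-(terpenyloxy)phenyl acetate | CC(=O)Oc1c(Oc2ccc(CC=C)cc2)cc(CC=C)cc1O[C@]3(C)CCC[C@]4(C)CC[C@@H](C(C)(C)O[Si](CC)(CC)CC)C[C@@H]43
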